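I am the chemist with the flasks below, and I want to know how much target stands in each at the end.

| flask | starting material | second substrate | free catalyst | temperature | remark | time |
|---|---|---|---|---|---|---|
| Friday's | 0.050 M | 1 equiv | 17 mol% | 10 °C | run made earlier |  |
| Sunday's | 0.050 M | 0.50 equiv | 17 mol% | 25 °C | run made earlier |  |
| Monday's | 0.050 M | 2 equiv | 17 mol% | 10 °C | run made earlier |  |
| Saturday's | 0.10 M | 1 equiv | 17 mol% | 25 °C | run made earlier |  |
| elm | 0.050 M | 1.00 equiv (fed, over 1.5 min) | 17 mol% |  | the addition at −15 °C, then warmed to 25 °C; the feed brings no volume worth counting | 4.0 min |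
| birch | 0.050 M (in portions, 5, over 1.5 min) | 1.00 equiv | 17 mol% | 25 °C | first portion at the start, last at 1.5 min | 4.0 min |
| larch | 0.050 M | 1.00 equiv | 17 mol% | 25 °C | everything together at the start | 4.0 min |
| alder | 0.050 M (fed, over 1.5 min) | 1.00 equiv | 17 mol% | 25 °C | all else is in the flask from the start; the feed brings no volume worth counting | 4.0 min |
| oak | 0.050 M | 1.00 equiv | 17 mol% |  | everything together at the start at −15 °C, warmed to 25 °C at 1.5 min | 4.0 min |

- Friday's (time / min: target / %, starting material / %): 1.00: 5.3, 83.8; 2.00: 11.0, 77.5; 3.00: 17.7, 70.8; 4.00: 23.7, 65.1; 5.00: 27.8, 60.9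
- Sunday's (time / min: target / %, starting material / %): 0.667: 11.9, 80.1; 1.33: 22.9, 69.2; 2.00: 34.6, 60.3; 2.50: 40.7, 52.8; 3.00: 45.3, 48.0
- Monday's (time / min: target / %, starting material / %): 1.33: 6.2, 83.4; 3.00: 16.2, 73.5; 4.00: 21.5, 69.2; 5.00: 26.1, 62.9; 6.00: 32.5, 57.9
- Saturday's (time / min: target / %, starting material / %): 0.250: 5.0, 84.8; 0.500: 10.5, 79.4; 0.833: 17.3, 71.9; 1.50: 30.8, 60.1; 3.00: 53.4, 38.0

(readings scatter by 0.5 percentage points)

* the best flask by amount of target, in percent of the starting material charged; "all alike" if 1.5 percentage points covers them all (elm / birch / larch / alder / oak / all alike)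
* amount of target at the end, in percent of the starting material charged, elm
* amount of target at the end, in percent of the starting material charged, birch
* amount of target at the end, in percent of the starting material charged, larch
* amount of target at the end, in percent of the starting material charged, alder
* amount of target at the end, in percent of the starting material charged, oak



First question: what feeds the target? In the first readings of Sunday's run, target and starting material together fall short of the charge by 7.95%, and in Saturday's by 10.5%. I read that gap as starting material bound on the catalyst. Dividing the gap by the rate at which target appears gives 0.479 min and 0.498 min. So I carry their mean, 0.488 min, as the emptying time of the bound part, the inverse of its turnover frequency.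

Second question: is the cold hold lost time? Friday's run gives 1.80 min at its lower temperature, and carrying that trend down gives 15.9 min at −15 °C. This is far longer than the hold of 1.5 min, so by this estimate a fully bound catalyst makes about 1.61% of the charge there. I therefore count 2.50 min of working time for oak and elm.

Third question: which curve do I read? Twice the second substrate moves the target at 4.00 min from 23.7% to 21.5%, so I use Sunday's curve. It reads 40.7% for oak and elm. Fed material arrives on average at 0.750 min, so alder and birch reach 47.6% by extending its last slope, and larch reaches 54.5%.

The forecast also puts larch first, at 57%, which is higher than my figure, with birch 49%, alder 49%, elm 39% and oak 39.5%, holding that “the cold period is essentially lost time”.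

The flasks give larch 54.2%, birch 48.8%, alder 48.6%, elm 40.0% and oak 39.9%, so larch is best.

    starting material + free catalyst ⇌ catalyst intermediate A (K = 41.0 L mol⁻¹, k = 2.60 L mol⁻¹ s⁻¹, Ea = 38.0 kJ mol⁻¹, ΔH = −65.0 kJ mol⁻¹)
    catalyst intermediate A ⇌ free catalyst + target (K = 0.110 M, k = 0.0400 s⁻¹, Ea = 69.0 kJ mol⁻¹, ΔH = −17.0 kJ mol⁻¹)
    second substrate + free catalyst ⇌ catalyst intermediate B (K = 130 L mol⁻¹, k = 1.00 L mol⁻¹ s⁻¹, Ea = 55.0 kJ mol⁻¹, ΔH = 19.0 kJ mol⁻¹)
    catalyst intermediate B → free catalyst + second product (k = 0.160 s⁻¹, Ea = 71.0 kJ mol⁻¹)
    (constants at 25 °C)

The bound part is catalyst intermediate A. My carried 0.488 min is longer than the 0.417 min that the forward constant of that step gives, so what I reckon with it is an estimate. In larch at 4.00 min catalyst intermediate A holds 35.1% of the catalyst, so I estimate its one-way flow to target, in fractions of the charge, at 0.122 min⁻¹. Left until 15 min, larch holds 4.47% of the charge as catalyst intermediate A, an estimated one-way flow of 0.0915 min⁻¹. Yet the target has gained on average 0.0216 min⁻¹ since the asked time, less than that estimated flow, and it stands at 78.0%. At 40.0 min larch reads 78.2% target, with 17.3% starting material beside it.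

(The earlier runs and the new flask are simulated for substances that don't exist, and the scatter is random.)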